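## The problem

Compound 25 is an achiral diaryl ether of two heptyl-substituted benzoic acids. Ring A carries the carboxyl at C1, the ether oxygen at C2, a methoxy at C4 and the heptyl chain at C6. Ring B carries the ether oxygen at C1', a free hydroxyl at C3', the carboxyl at C4', heptyl at C5' and a methoxy at C6', so that C2'–H is its only unsubstituted position. There is no stereocentre; the whole difficulty is regiochemical. Ring B is pentasubstituted with three different oxygen functions, and the one that must stay a free phenol has ethers as its oxygen neighbours, so a late selective demethylation is unattractive. The ether oxygen is flanked by the C1 carboxyl on ring A and by the C6' methoxy on ring B, a doubly ortho-substituted linkage that metal-catalysed C–O couplings form reluctantly. Both acids are electron-rich, ortho-oxygenated benzoic acids that lose CO2 under acid or heat, and ring B is a hydroquinone monomethyl ether that is easily oxidised, so the final unveiling must be neutral and mild. The enabling feature is the C3' hydroxyl para to the C6' methoxy, with the C1' aryloxy group beside that methoxy and C2' unsubstituted. This is the pattern released when a 4-alkenyl-4-methoxy-3-aryloxycyclobut-2-enone ring-expands: the ketene carbonyl becomes C3'–OH, the quaternary methoxy carbon becomes C6', the aryloxy enol carbon becomes C1', and the two alkene carbons become C5' and C4'. Ring B can therefore be grown from a four-carbon squarate unit onto a finished ring A, and the hindered ether is made at a cyclobutenedione carbon by addition–elimination rather than at an arene.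

## Retrosynthesis

**End game (25 back to 21).** The benzyl ester C–O bond of 24 is cut last, because hydrogenolysis is the only neutral way to free the ring A acid without risking decarboxylation. The C4' carboxyl of 24 is traced back through salicylaldehyde 23 and benzylic alcohol 22 to silyl ether 21. The carbon is carried at the alcohol oxidation state because an alkenyl nucleophile with an ester on its terminus would lactonise onto the alkoxide it creates. The forward steps must tolerate a free phenol and a benzyl ester: fluoride, MnO2 and buffered chlorite meet this.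

**Key disconnection (21 back to 18).** The C3'–C4' bond is cut, which opens ring B to dienylketene 19 (through cyclohexadienone 20) and further to cyclobutenone 18. Cutting the ether C–O bond instead would leave the pentasubstituted ring B unsolved and would demand a doubly ortho-hindered coupling. The ring expansion fixes all five substituents of ring B by the connectivity of 18 alone. The precursor 18 has a four-membered ring and an acyclic alkene in place of a pentasubstituted arene. The forward reaction needs outward rotation of the methoxy group during ring opening and a ring closure that outruns side reactions of the ketene.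

**Assembly of the cyclobutenone (18 back to 11 and 15).** The bond between the quaternary ring carbon and the alkenyl carbon and the O–methyl bond are cut, giving aryl semisquarate 11 and alkenyl iodide 15 (through alkenyllithium 16 and alkoxide 17). This is the standard entry to 4-alkenyl-4-alkoxycyclobutenones and is convergent. The addition must go 1,2 to the ketone-like carbonyl next to the aryloxy carbon, must spare the hindered benzyl ester, and the tertiary alkoxide must be methylated before it can revert.

**Ether bond (11 back to 4 and 9).** The O–C bond between the ring A oxygen and the cyclobutene carbon is cut, giving phenol 4 and semisquaric chloride 9. The ether is formed by addition–elimination at a vinylogous acid chloride, which is far easier than an arene–oxygen coupling next to an ester. The phenoxide 10 must substitute once and the product must survive isolation.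

**Four-carbon unit (9 back to 5).** Chloride 9 comes from semisquaric acid 8, which comes from its isopropyl ester 7, made by reduction and acid-mediated transposition of diisopropyl squarate 5 through hydroxy ketone 6. Each step is a functional group exchange on a symmetrical, purchasable squarate.

**Alkenyl donor (15 back to 12).** The C–I bond and the silyl ether are cut, giving dec-2-yn-1-ol 12. Hydroxyl-directed trans-hydroalumination through aluminate 13 puts the metal, and then iodine, on C3 to give 14. Only this regiochemistry matters, since the alkene geometry is lost on aromatisation.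

**Ring A (4 back to 1).** The methyl ether, the benzyl ester and the C1 carboxyl are removed in turn (4 to 3 to 2 to 1), leading to 5-heptylresorcinol 1. Ortho-carboxylation of a 5-alkylresorcinol, carboxylate-selective benzylation and methylation of the non-chelated para hydroxyl are each established on orsellinate-type systems.

## Roads not taken

**Alternative 1:** Both aryl–heptyl bonds are cut, leading to the unalkylated diacid A1. In the forward direction Pd(OAc)2 (divalent palladium) with a mono-N-acetyl amino acid ligand and Ag2CO3 would couple potassium heptyltrifluoroborate A2 at the one free ortho C–H of each carboxylate to give A3, the C3' methyl ether of 25. A final cleavage of that methyl ether would follow.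
- Merits: each carboxyl has exactly one ortho C–H, so the sites are unambiguous; the chains arrive last; no protecting groups are needed. The route could be roughly half as long as the chosen one, and in step economy it is clearly better.
- Weak points: a primary alkyl group with β-hydrogens is a poor partner in carboxylate-directed C–H coupling, since β-hydride elimination competes. The C5'–H of ring B lies between the carboxyl and the C6' methoxy and is hindered. Two independent C–H activations must both go to completion on one molecule. The hindered ether of A1 still has to be made by a conventional coupling. The last step is a Lewis-acid demethylation on an acid that decarboxylates easily.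
- Comparison: the chosen plan is longer, but it sets every substituent of ring B by connectivity and never has to differentiate methyl ethers.

**Alternative 2:** The C2–O ether bond and the C1–carboxyl bond of ring A are cut together. CsF would release the aryne from silyl triflate A4, the phenoxide of ring B phenol A5 would add at the aryne carbon remote from bromine, and the resulting aryl anion would capture CO2 to give bromo acid A6. The heptyl chain would then be installed by an sp2–sp3 cross-coupling at the bromide, followed by hydrogenolysis.
- Merits: the hindered ether and the carboxyl are formed in one operation; the site of phenoxide attack is well predicted by the inductive effect of bromine; few steps follow the key step. In forming the ether bond this road is at least as direct as the chosen one.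
- Weak points: the ring B partner A5 already contains the whole pentasubstituted pattern, so the main problem is only moved elsewhere. The aryl anion next to bromine can be protonated instead of carboxylated or can lose bromide. The alkylation must then be done at a bromide flanked by two substituents.
- Comparison: the chosen plan spends its key step on ring B, the ring that is hard to make, and gets ring A in three routine steps from 1.

**Alternative 3:** The C1–C2 and C5–C6 bonds of ring A are cut. Pyrone A7 would add through its carbons 6 and 3 to benzyl dec-2-ynoate A8, and loss of CO2 from the bicyclic lactone would give A9, the tribenzyl-protected target.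
- Merits: the polarity of the electron-rich pyrone and the ynoate matches the required regiochemistry; the arene forms at the correct oxidation level; A9 is one hydrogenolysis from 25. Its end game is better than the four steps the chosen plan needs after its key step.
- Weak points: a 6-aryloxy-2-pyrone is an acylal-like electrophile that is hard to prepare and prone to ring opening. A β-alkyl ynoate is a sluggish dienophile, and the temperatures needed endanger A7. As in alternative 2, ring B must be supplied complete, through its own multistep synthesis.
- Comparison: the chosen plan has the longer end game, but its cycloaromatisation builds the ring that no simple aromatic starting material provides.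

Key step: step 11

## Route

Remark on the chemistry: diisopropyl squarate 5, the purchasable diester of squaric acid, is used as the four-carbon starting material; 5-heptylresorcinol 1 and dec-2-yn-1-ol 12 are likewise taken as purchasable.

Step 1
Reactants: 1 5-heptylresorcinol
Product: 2 2-heptyl-4,6-dihydroxybenzoic acid
Conditions: MeOMgOCO2Me, DMF, 120 °C; then 1 M HCl, 0 °C
Reagents that add atoms: methyl magnesium carbonate, COC(=O)O[Mg]OC
Why: Kolbe–Schmitt-type ortho-carboxylation through a magnesium chelate, which on 5-alkylresorcinols places the carboxyl between a hydroxyl and the alkyl chain; cold acidic work-up limits decarboxylation.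

Step 2
Reactants: 2 2-heptyl-4,6-dihydroxybenzoic acid
Product: 3 benzyl 2-heptyl-4,6-dihydroxybenzoate
Conditions: BnBr, KHCO3, DMF, 23 °C
Reagents that add atoms: benzyl bromide, BrCc1ccccc1
Why: Carboxylate O-alkylation; hydrogen carbonate ionises only the carboxylic acid, so the phenols stay free.

Step 3
Reactants: 3 benzyl 2-heptyl-4,6-dihydroxybenzoate
Product: 4 benzyl 2-heptyl-6-hydroxy-4-methoxybenzoate
Conditions: MeI (1.1 equiv), K2CO3, acetone, 23 to 40 °C
Reagents that add atoms: iodomethane, CI
Why: Williamson etherification selective for the para hydroxyl, because the ortho hydroxyl is held in a hydrogen bond to the ester carbonyl, as in orsellinate chemistry.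

Step 4
Reactants: 5 diisopropyl squarate (3,4-diisopropoxycyclobut-3-ene-1,2-dione)
Product: 7 3-isopropoxycyclobut-3-ene-1,2-dione, via 4-hydroxy-2,3-diisopropoxycyclobut-2-en-1-one 6 (not isolated)
Conditions: LiAlH(Ot-Bu)3, THF, −78 to 0 °C; then 12 M HCl, CH2Cl2, 23 °C
Reagents that add atoms: water (from aqueous HCl; its oxygen becomes the new carbonyl oxygen), O
Why: Mono-reduction of one carbonyl of the symmetrical squarate, then acid-promoted ionisation of the allylic hydroxyl, addition of water to the alkoxy-stabilised cation and loss of isopropanol (1,3-carbonyl transposition), the standard preparation of 3-alkoxycyclobutenediones.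

Step 5
Reactants: 7 3-isopropoxycyclobut-3-ene-1,2-dione
Product: 8 semisquaric acid (3-hydroxycyclobut-3-ene-1,2-dione)
Conditions: 2 M HCl, THF, 23 °C; evaporation
Reagents that add atoms: water, O
Why: Hydrolysis of a vinylogous ester by addition–elimination; squarate esters hydrolyse readily and the strongly acidic product is isolated by evaporation.

Step 6
Reactants: 8 semisquaric acid
Product: 9 semisquaric chloride (3-chlorocyclobut-3-ene-1,2-dione)
Conditions: (COCl)2, DMF (cat.), CH2Cl2, 0 to 23 °C
Reagents that add atoms: oxalyl chloride, ClC(=O)C(Cl)=O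
Why: Conversion of a vinylogous carboxylic acid into its chloride with the chloroiminium species from oxalyl chloride and DMF, as used for the chlorides of squaric and semisquaric acid.

Step 7
Reactants: 4 benzyl 2-heptyl-6-hydroxy-4-methoxybenzoate, 9 semisquaric chloride
Product: 11 benzyl 2-[(3,4-dioxocyclobut-1-en-1-yl)oxy]-6-heptyl-4-methoxybenzoate, via sodium phenoxide 10 (not isolated)
Conditions: 4, NaH, THF, 0 °C; then added to 9 (1.2 equiv), THF, −78 to 0 °C; non-aqueous work-up
Reagents that add atoms: none
Why: Addition–elimination of a phenoxide at the chlorine-bearing carbon of a vinylogous acid chloride; inverse addition keeps the chloride in excess so that a second phenoxide does not add to the product.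

Step 8
Reactants: 12 dec-2-yn-1-ol
Product: 14 (2Z)-3-iododec-2-en-1-ol, via cyclic alkenylaluminate 13 (not isolated)
Conditions: NaAlH2(OCH2CH2OMe)2, THF, 0 to 23 °C; EtOAc; then I2, THF, −78 to 0 °C
Reagents that add atoms: iodine, II
Why: Hydroxyl-directed trans-hydroalumination delivers hydride to C2 and aluminium to C3 in a five-membered aluminate; iodinolysis with retention gives the (Z)-3-iodo allylic alcohol.

Step 9
Reactants: 14 (2Z)-3-iododec-2-en-1-ol
Product: 15 tert-butyl{[(2Z)-3-iododec-2-en-1-yl]oxy}dimethylsilane
Conditions: TBSCl, imidazole, CH2Cl2, 23 °C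
Reagents that add atoms: tert-butyldimethylsilyl chloride, CC(C)(C)[Si](C)(C)Cl
Why: Standard silylation of a primary alcohol; the silyl ether tolerates t-BuLi and the later thermolysis.

Step 10
Reactants: 15 tert-butyl{[(2Z)-3-iododec-2-en-1-yl]oxy}dimethylsilane, 11 benzyl 2-[(3,4-dioxocyclobut-1-en-1-yl)oxy]-6-heptyl-4-methoxybenzoate
Product: 18 benzyl 2-({4-[(2Z)-1-{[tert-butyl(dimethyl)silyl]oxy}dec-2-en-3-yl]-4-methoxy-3-oxocyclobut-1-en-1-yl}oxy)-6-heptyl-4-methoxybenzoate (racemic), via alkenyllithium 16 (not isolated), via lithium alkoxide 17 (not isolated)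
Conditions: 15, t-BuLi (2 equiv), Et2O, −78 °C; transferred to 11, THF, −78 °C; then MeOTf, −78 to 0 °C
Reagents that add atoms: methyl triflate, COS(=O)(=O)C(F)(F)F
Why: Iodine–lithium exchange with retention, then 1,2-addition of the alkenyllithium to the ketone-like carbonyl next to the aryloxy carbon (the other carbonyl is deactivated as a vinylogous ester), and in situ O-methylation of the tertiary alkoxide; the quaternary centre forms as a racemate and is destroyed in step 11.

Step 11
Reactants: 18 the 4-alkenyl-4-methoxy-3-aryloxycyclobutenone
Product: 21 benzyl 2-[4-({[tert-butyl(dimethyl)silyl]oxy}methyl)-3-heptyl-5-hydroxy-2-methoxyphenoxy]-6-heptyl-4-methoxybenzoate, via dienylketene 19 (not isolated), via cyclohexadienone 20 (not isolated)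
Conditions: PhMe (0.01 M, degassed), 110 °C
Reagents that add atoms: none
Why: Heating should open the cyclobutenone by a conrotatory 4π electrocyclic cleavage of the bond between the carbonyl carbon and the quaternary carbon, giving dienylketene 19. A thermally allowed disrotatory 6π electrocyclisation then joins the ketene carbon to the alkene terminus, forming the C3'–C4' bond and the six-membered ring B as cyclohexadienone 20, which enolises to phenol 21. The closest known reaction type is the thermal rearrangement of 4-alkenyl-4-alkoxy- or 4-hydroxycyclobutenones, made from cyclobutenediones and alkenyllithiums, to hydroquinone monoethers. No stereocentre remains: the racemic quaternary carbon becomes C6' and the transient sp3 carbon of 20 is lost on tautomerisation, which also erases the alkene geometry. The step needs torquoselectivity, and the donor methoxy group on the quaternary carbon should rotate outward, which turns the alkenyl group inward toward the ketene. The regiochemistry is fixed by the connectivity of 18: the ketene carbonyl becomes the C3' hydroxyl, the methoxy carbon C6', the aryloxy carbon C1', and the heptyl and silyloxymethyl carbons C5' and C4'. The conditions are neutral, so the benzyl ester and the silyl ether are left untouched, and high dilution disfavours ketene dimerisation.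

Step 12
Reactants: 21 the ring B phenol silyl ether
Product: 22 benzyl 2-[3-heptyl-5-hydroxy-4-(hydroxymethyl)-2-methoxyphenoxy]-6-heptyl-4-methoxybenzoate
Conditions: Bu4NF, AcOH, THF, 0 to 23 °C
Reagents that add atoms: none
Why: Fluoride-induced cleavage of the silyl ether; acetic acid buffering keeps the phenol protonated and avoids base-induced side reactions of the ortho-hydroxybenzyl alcohol.

Step 13
Reactants: 22 the ortho-hydroxybenzyl alcohol
Product: 23 benzyl 2-(4-formyl-3-heptyl-5-hydroxy-2-methoxyphenoxy)-6-heptyl-4-methoxybenzoate
Conditions: activated MnO2, CH2Cl2, 23 °C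
Reagents that add atoms: none
Why: Chemoselective oxidation of a benzylic alcohol to the aldehyde, which is stabilised by a hydrogen bond to the ortho hydroxyl; MnO2 does not oxidise the phenol under these conditions.

Step 14
Reactants: 23 the salicylaldehyde
Product: 24 4-{2-[(benzyloxy)carbonyl]-3-heptyl-5-methoxyphenoxy}-2-heptyl-6-hydroxy-3-methoxybenzoic acid
Conditions: NaClO2, NaH2PO4, 2-methyl-2-butene (excess), t-BuOH/H2O, 0 to 23 °C
Reagents that add atoms: sodium chlorite, [Na+].[O-]Cl=O
Why: Pinnick oxidation of the aldehyde to the acid under buffered conditions; excess alkene scavenges HOCl before it can chlorinate the electron-rich ring.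

Step 15
Reactants: 24 the monobenzyl ester
Product: 25 2-(4-carboxy-3-heptyl-5-hydroxy-2-methoxyphenoxy)-6-heptyl-4-methoxybenzoic acid
Conditions: H2 (1 atm), Pd/C, EtOAc, 23 °C
Reagents that add atoms: none
Why: Neutral hydrogenolysis of the benzyl ester frees the ring A acid without acid or heat, which both salicylate-type acids would not tolerate.

## Compound list

1 | 5-heptylresorcinol | CCCCCCCc1cc(O)cc(O)c1 | starting material
2 | 2-heptyl-4,6-dihydroxybenzoic acid | CCCCCCCc1cc(O)cc(O)c1C(=O)O | intermediate
3 | benzyl 2-heptyl-4,6-dihydroxybenzoate | CCCCCCCc1cc(O)cc(O)c1C(=O)OCc1ccccc1 | intermediate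
4 | benzyl 2-heptyl-6-hydroxy-4-methoxybenzoate | CCCCCCCc1cc(OC)cc(O)c1C(=O)OCc1ccccc1 | intermediate
5 | diisopropyl squarate (3,4-diisopropoxycyclobut-3-ene-1,2-dione) | CC(C)OC1=C(OC(C)C)C(=O)C1=O | starting material
6 | 4-hydroxy-2,3-diisopropoxycyclobut-2-en-1-one (racemic) | CC(C)OC1=C(OC(C)C)C(O)C1=O | intermediate
7 | 3-isopropoxycyclobut-3-ene-1,2-dione | CC(C)OC1=CC(=O)C1=O | intermediate
8 | semisquaric acid (3-hydroxycyclobut-3-ene-1,2-dione) | OC1=CC(=O)C1=O | intermediate
9 | semisquaric chloride (3-chlorocyclobut-3-ene-1,2-dione) | ClC1=CC(=O)C1=O | intermediate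
10 | sodium 2-[(benzyloxy)carbonyl]-3-heptyl-5-methoxyphenoxide | CCCCCCCc1cc(OC)cc([O-])c1C(=O)OCc1ccccc1.[Na+] | intermediate
11 | benzyl 2-[(3,4-dioxocyclobut-1-en-1-yl)oxy]-6-heptyl-4-methoxybenzoate | CCCCCCCc1cc(OC)cc(OC2=CC(=O)C2=O)c1C(=O)OCc1ccccc1 | intermediate
12 | dec-2-yn-1-ol | CCCCCCCC#CCO | starting material
13 | sodium 3-heptyl-2,2-bis(2-methoxyethoxy)-2,5-dihydro-1,2-oxaaluminol-2-uide (cyclic alkenylaluminate) | CCCCCCCC1=CCO[Al-]1(OCCOC)OCCOC.[Na+] | intermediate
14 | (2Z)-3-iododec-2-en-1-ol | CCCCCCC/C(I)=C/CO | intermediate
15 | tert-butyl{[(2Z)-3-iododec-2-en-1-yl]oxy}dimethylsilane | CCCCCCC/C(I)=C/CO[Si](C)(C)C(C)(C)C | intermediate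
16 | 3-lithio analogue of 15, lithium cis to the silyloxymethyl group (alkenyllithium) | CCCCCCC/C([Li])=C/CO[Si](C)(C)C(C)(C)C | intermediate
17 | lithium alkoxide of the 4-hydroxy analogue of 18 (racemic) | CCCCCCC/C(=C/CO[Si](C)(C)C(C)(C)C)C1(O[Li])C(Oc2cc(OC)cc(CCCCCCC)c2C(=O)OCc2ccccc2)=CC1=O | intermediate
18 | benzyl 2-({4-[(2Z)-1-{[tert-butyl(dimethyl)silyl]oxy}dec-2-en-3-yl]-4-methoxy-3-oxocyclobut-1-en-1-yl}oxy)-6-heptyl-4-methoxybenzoate (racemic) | CCCCCCC/C(=C/CO[Si](C)(C)C(C)(C)C)C1(OC)C(Oc2cc(OC)cc(CCCCCCC)c2C(=O)OCc2ccccc2)=CC1=O | intermediate
19 | dienylketene from ring opening of 18, methoxy outward and alkenyl group cis to the ketene (both C=C bonds Z) | O=C=C/C(Oc1cc(OC)cc(CCCCCCC)c1C(=O)OCc1ccccc1)=C(OC)\C(CCCCCCC)=C/CO[Si](C)(C)C(C)(C)C | intermediate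
20 | 3-aryloxy-5-heptyl-4-methoxy-6-(silyloxymethyl)cyclohexa-2,4-dien-1-one, keto tautomer of 21 (racemic) | O=C1C=C(Oc2cc(OC)cc(CCCCCCC)c2C(=O)OCc2ccccc2)C(OC)=C(CCCCCCC)C1CO[Si](C)(C)C(C)(C)C | intermediate
21 | benzyl 2-[4-({[tert-butyl(dimethyl)silyl]oxy}methyl)-3-heptyl-5-hydroxy-2-methoxyphenoxy]-6-heptyl-4-methoxybenzoate | CCCCCCCc1cc(OC)cc(Oc2cc(O)c(CO[Si](C)(C)C(C)(C)C)c(CCCCCCC)c2OC)c1C(=O)OCc1ccccc1 | intermediate
22 | benzyl 2-[3-heptyl-5-hydroxy-4-(hydroxymethyl)-2-methoxyphenoxy]-6-heptyl-4-methoxybenzoate | CCCCCCCc1cc(OC)cc(Oc2cc(O)c(CO)c(CCCCCCC)c2OC)c1C(=O)OCc1ccccc1 | intermediate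
23 | benzyl 2-(4-formyl-3-heptyl-5-hydroxy-2-methoxyphenoxy)-6-heptyl-4-methoxybenzoate | CCCCCCCc1cc(OC)cc(Oc2cc(O)c(C=O)c(CCCCCCC)c2OC)c1C(=O)OCc1ccccc1 | intermediate
24 | 4-{2-[(benzyloxy)carbonyl]-3-heptyl-5-methoxyphenoxy}-2-heptyl-6-hydroxy-3-methoxybenzoic acid | CCCCCCCc1cc(OC)cc(Oc2cc(O)c(C(=O)O)c(CCCCCCC)c2OC)c1C(=O)OCc1ccccc1 | intermediate
25 | 2-(4-carboxy-3-heptyl-5-hydroxy-2-methoxyphenoxy)-6-heptyl-4-methoxybenzoic acid | CCCCCCCc1cc(OC)cc(Oc2cc(O)c(C(=O)O)c(CCCCCCC)c2OC)c1C(=O)O | target

## Step count and risks

Total step count: 15. Longest linear sequence: 10 steps (steps 1, 2, 3, 7, 10, 11, 12, 13, 14, 15; the squarate branch through steps 4, 5, 6 is equally long).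

**Step 11 (key step).** The (Z)-alkene turns its silyloxymethyl group into the forming ring, which may slow the 6π closure. The dienylketene could then be lost to dimerisation or to capture by traces of water. On prolonged heating the product could also lose silanol from the ortho-silyloxymethyl phenol. Fallback: change the oxidation level of the terminus before the ring expansion. Starting from 18, buffered Bu4NF would give the allylic alcohol benzyl 2-heptyl-6-({4-[(2Z)-1-hydroxydec-2-en-3-yl]-4-methoxy-3-oxocyclobut-1-en-1-yl}oxy)-4-methoxybenzoate F1. MnO2 would oxidise it to the enal benzyl 2-heptyl-4-methoxy-6-({4-methoxy-3-oxo-4-[(2Z)-1-oxodec-2-en-3-yl]cyclobut-1-en-1-yl}oxy)benzoate F2. Thermolysis of F2 in toluene would then deliver salicylaldehyde 23 directly. The inward group is now a small planar formyl group, and the product has no benzylic leaving group. The fallback rejoins the route at 23 with the same number of steps.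

**Step 7.** The aryl semisquarate is a highly electrophilic vinylogous aryl ester. The aryloxy group may be lost by hydrolysis during isolation, a second phenoxide may add, and the volatile, moisture-sensitive chloride 9 may be lost. Fallback: build the same compound from a dichloride and remove the extra chlorine. Starting from 4 (as phenoxide 10), reaction with purchasable 3,4-dichlorocyclobut-3-ene-1,2-dione F3 at −78 °C would give benzyl 2-[(2-chloro-3,4-dioxocyclobut-1-en-1-yl)oxy]-6-heptyl-4-methoxybenzoate F4. The remaining vinylogous acid chloride would then be reduced with Bu3SnH (1 equiv) and Pd(PPh3)4, the counterpart of the acid chloride to aldehyde reduction, to return to the route at 11. This also bypasses steps 4 to 6, but the mono-substitution and the chemoselective hydride transfer are less secure than the main sequence.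

**Step 10.** Conjugate addition–elimination that expels the ring A phenoxide may compete with 1,2-addition. The alkenyllithium may attack the benzyl ester. The hindered tertiary alkoxide may be methylated incompletely while MeOTf is consumed by the ether solvent. Transmetalation to the organocerium reagent with CeCl3 is the first adjustment. Fallback: separate addition and methylation. Starting from 11 and 16, an NH4Cl quench of 17 would give the isolable tertiary alcohol benzyl 2-({4-[(2Z)-1-{[tert-butyl(dimethyl)silyl]oxy}dec-2-en-3-yl]-4-hydroxy-3-oxocyclobut-1-en-1-yl}oxy)-6-heptyl-4-methoxybenzoate F5. Purdie methylation (MeI, Ag2O, MeCN) under neutral conditions would rejoin the route at 18.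

**Step 14.** HOCl may chlorinate the electron-rich ring B at C2', or the hydroquinone monoether may be oxidised toward a quinone, because the phenol is free during the chlorite oxidation. Fallback: mask the phenol with a group that the last step removes anyway. Starting from 23, BnBr and K2CO3 would give benzyl 2-[5-(benzyloxy)-4-formyl-3-heptyl-2-methoxyphenoxy]-6-heptyl-4-methoxybenzoate F6. Pinnick oxidation would give 6-(benzyloxy)-4-{2-[(benzyloxy)carbonyl]-3-heptyl-5-methoxyphenoxy}-2-heptyl-3-methoxybenzoic acid F7. Hydrogenolysis over Pd/C would cleave the benzyl ether and the benzyl ester together and rejoin the route at 25, at the cost of one extra step.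

## Further compounds

F1 | step 11 | benzyl 2-heptyl-6-({4-[(2Z)-1-hydroxydec-2-en-3-yl]-4-methoxy-3-oxocyclobut-1-en-1-yl}oxy)-4-methoxybenzoate (racemic) | CCCCCCC/C(=C/CO)C1(OC)C(Oc2cc(OC)cc(CCCCCCC)c2C(=O)OCc2ccccc2)=CC1=O
F2 | step 11 | benzyl 2-heptyl-4-methoxy-6-({4-methoxy-3-oxo-4-[(2Z)-1-oxodec-2-en-3-yl]cyclobut-1-en-1-yl}oxy)benzoate (racemic) | CCCCCCC/C(=C/C=O)C1(OC)C(Oc2cc(OC)cc(CCCCCCC)c2C(=O)OCc2ccccc2)=CC1=O
F3 | step 7 | 3,4-dichlorocyclobut-3-ene-1,2-dione | ClC1=C(Cl)C(=O)C1=O
F4 | step 7 | benzyl 2-[(2-chloro-3,4-dioxocyclobut-1-en-1-yl)oxy]-6-heptyl-4-methoxybenzoate | CCCCCCCc1cc(OC)cc(OC2=C(Cl)C(=O)C2=O)c1C(=O)OCc1ccccc1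
F5 | step 10 | benzyl 2-({4-[(2Z)-1-{[tert-butyl(dimethyl)silyl]oxy}dec-2-en-3-yl]-4-hydroxy-3-oxocyclobut-1-en-1-yl}oxy)-6-heptyl-4-methoxybenzoate (racemic) | CCCCCCC/C(=C/CO[Si](C)(C)C(C)(C)C)C1(O)C(Oc2cc(OC)cc(CCCCCCC)c2C(=O)OCc2ccccc2)=CC1=O
F6 | step 14 | benzyl 2-[5-(benzyloxy)-4-formyl-3-heptyl-2-methoxyphenoxy]-6-heptyl-4-methoxybenzoate | CCCCCCCc1cc(OC)cc(Oc2cc(OCc3ccccc3)c(C=O)c(CCCCCCC)c2OC)c1C(=O)OCc1ccccc1
F7 | step 14 | 6-(benzyloxy)-4-{2-[(benzyloxy)carbonyl]-3-heptyl-5-methoxyphenoxy}-2-heptyl-3-methoxybenzoic acid | CCCCCCCc1cc(OC)cc(Oc2cc(OCc3ccccc3)c(C(=O)O)c(CCCCCCC)c2OC)c1C(=O)OCc1ccccc1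
A1 | alternative 1 | 2-(4-carboxy-2,5-dimethoxyphenoxy)-4-methoxybenzoic acid | COc1ccc(C(=O)O)c(Oc2cc(OC)c(C(=O)O)cc2OC)c1
A2 | alternative 1 | potassium heptyltrifluoroborate | CCCCCCC[B-](F)(F)F.[K+]
A3 | alternative 1 | 2-(4-carboxy-3-heptyl-2,5-dimethoxyphenoxy)-6-heptyl-4-methoxybenzoic acid | CCCCCCCc1cc(OC)cc(Oc2cc(OC)c(C(=O)O)c(CCCCCCC)c2OC)c1C(=O)O
A4 | alternative 2 | 2-bromo-4-methoxy-6-(trimethylsilyl)phenyl trifluoromethanesulfonate | COc1cc(Br)c(OS(=O)(=O)C(F)(F)F)c([Si](C)(C)C)c1
A5 | alternative 2 | benzyl 2-(benzyloxy)-6-heptyl-4-hydroxy-5-methoxybenzoate | CCCCCCCc1c(OC)c(O)cc(OCc2ccccc2)c1C(=O)OCc1ccccc1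
A6 | alternative 2 | 2-{5-(benzyloxy)-4-[(benzyloxy)carbonyl]-3-heptyl-2-methoxyphenoxy}-6-bromo-4-methoxybenzoic acid | COc1cc(Br)c(C(=O)O)c(Oc2cc(OCc3ccccc3)c(C(=O)OCc3ccccc3)c(CCCCCCC)c2OC)c1
A7 | alternative 3 | benzyl 2-(benzyloxy)-6-heptyl-5-methoxy-4-[(4-methoxy-2-oxo-2H-pyran-6-yl)oxy]benzoate | COc1cc(Oc2cc(OCc3ccccc3)c(C(=O)OCc3ccccc3)c(CCCCCCC)c2OC)oc(=O)c1
A8 | alternative 3 | benzyl dec-2-ynoate | CCCCCCCC#CC(=O)OCc1ccccc1
A9 | alternative 3 | benzyl 2-(benzyloxy)-4-{2-[(benzyloxy)carbonyl]-3-heptyl-5-methoxyphenoxy}-6-heptyl-5-methoxybenzoate | CCCCCCCc1cc(OC)cc(Oc2cc(OCc3ccccc3)c(C(=O)OCc3ccccc3)c(CCCCCCC)c2OC)c1C(=O)OCc1ccccc1
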